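**Retrosynthetic overview**

1. The target (cis-fused: 10-CH3 and 5-H on the same face) is cut at C12–C13 into a bicyclic C12 iodide and the (E,E)-trienyl iodide made from geranyl bromide (B-alkyl Suzuki coupling). The C8 carbinol comes from methyl addition to a C8 ketone on the convex β face.
2. Structural feature used: the gem-dimethyl carbon C4 is bonded to the ring-fusion methine C5 shared by ring A and ring B. This matches the gem-dimethyl cyclobutane carbon and its bridgehead in (−)-verbenone, whose ten carbons become C4 with both methyls, C5–C10 and C1.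
3. Ring A is therefore disconnected at C3–C4: a Lewis acid on the C8 ketone breaks the cyclobutane bond C7–C4, and the tertiary C4 cation is trapped by a (Z)-vinylsilane tethered to C10. The (Z)-isomer is chosen so that the C–Si bond is axial and can stabilise the charge at C2 during 6-endo closure.
4. The precursor is assembled on verbenone: bromination of the ring methyl (→ C1), alkynylstannane coupling and cis-semihydrogenation (C2, C3), Me2CuLi anti to the bridge (C10 methyl; tether pushed syn to C4, which fixes the cis fusion), then enolate alkylation with methyl bromoacetate (C9 configuration, C11, C12).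
5. Ring order: ring B is the six-membered ring of verbenone (C5 from the chiral pool); ring A is closed last, in the key step. C2=C3 is then hydrogenated and C8, C12 and the side chain are finished.

Key step: step 6

Assumption: carbons are numbered as in a labdane (decalin C1–C10, C4 gem-dimethyl, C5/C10 ring fusion, C8 carbinol with methyl C17, C9 bearing the chain C11, C12, C13 …) and β is the face of the C10 methyl; read this way the SMILES is the cis-fused isomer (5β-H, 10β-CH3, 9β-chain, 8α-OH; 5R,8R,9R,10S), and that isomer is the one made.

**Route**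

Step 1
Reactants: 1 (1S,5S)-(−)-verbenone
Product: 2 10-bromoverbenone [4-(bromomethyl)-6,6-dimethylbicyclo[3.1.1]hept-3-en-2-one; bridgeheads as in 1]
Conditions: NBS, AIBN (cat.), PhCF3, 80 °C
Reagents that add atoms: N-bromosuccinimide, O=C1CCC(=O)N1Br
Why: Wohl–Ziegler allylic bromination; the methyl hydrogens are the only ones that give a conjugated allylic radical, because the bridgehead C–H is held orthogonal to the enone π system.

Step 2
Reactants: 2 10-bromoverbenone; 3 tributyl[(trimethylsilyl)ethynyl]stannane
Product: 4 4-[3-(trimethylsilyl)prop-2-ynyl]-6,6-dimethylbicyclo[3.1.1]hept-3-en-2-one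
Conditions: Pd2(dba)3 (cat.), P(2-furyl)3, THF, 50 °C
Reagents that add atoms: none
Why: Stille coupling of an allylic bromide with an alkynylstannane; the π-allylpalladium intermediate should couple at the unhindered CH2 terminus, which keeps the enone conjugated, and the neutral conditions do not isomerise the skipped enyne.

Step 3
Reactants: 4 silylpropynyl enone
Product: 5 4-[(Z)-3-(trimethylsilyl)prop-2-enyl]-6,6-dimethylbicyclo[3.1.1]hept-3-en-2-one
Conditions: H2 (1 atm), Pd/CaCO3 poisoned with Pb(OAc)2 (Lindlar catalyst), quinoline, EtOAc, rt
Reagents that add atoms: none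
Why: Lindlar semihydrogenation adds H2 syn to the silylalkyne and should give the (Z)-vinylsilane, the geometry the ring closure needs, while the hindered trisubstituted enone alkene is not reduced on the poisoned catalyst.

Step 4
Reactants: 5 (Z)-silylallyl enone
Product: 6 4-methyl-4-[(Z)-3-(trimethylsilyl)allyl]nopinone (methyl anti and silylallyl syn to the gem-dimethyl bridge)
Conditions: Me2CuLi (from MeLi and CuI), Et2O, −20 to 0 °C; aq NH4Cl
Reagents that add atoms: lithium dimethylcuprate, [Li+].C[Cu-]C (from methyllithium, [Li]C, and CuI)
Why: Organocuprate conjugate addition; the methyl group should enter anti to the gem-dimethyl bridge, as Me2CuLi does with verbenone itself, so the new quaternary centre (future C10) carries the tether syn to the bridge carbon that becomes C4.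

Step 5
Reactants: 6 4-methyl-4-[(Z)-3-(trimethylsilyl)allyl]nopinone; 7 methyl bromoacetate
Product: 9 key precursor [6 carrying CH2CO2CH3 on C3 of the nopinone anti to the gem-dimethyl bridge and cis to the 4-methyl], via lithium enolate 8 (not isolated)
Conditions: LiN(iPr)2, THF, −78 °C; then 7, DMPU, −78 to −20 °C
Reagents that add atoms: none
Why: Kinetic enolate alkylation (only C3 can enolise, the bridgehead cannot); the electrophile should approach anti to the gem-dimethyl bridge, whose syn-methyl covers the other face, which places the acetate arm cis to the new methyl (future 9β).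

Step 6
Reactants: 9 key precursor
Product: 12 cis-fused 2-en-8-one keto ester [methyl (4,4,10-trimethyl-8-oxodecal-2-en-9-yl)acetate; 5β-H 10β-CH3 9β-arm], via ring-opened C4 cation titanium enolate 10 (not isolated), via cyclised titanium enolate 11 (not isolated)
Conditions: TiCl4 (2.5 equiv), 2,6-di-tert-butyl-4-methylpyridine (0.2 equiv), CH2Cl2, −78 to 0 °C; then water
Reagents that add atoms: none
Why: Proposed new method: TiCl4 on the C8 carbonyl should ionise the strained C7–C4 cyclobutane bond, which overlaps with the carbonyl π* orbital, to the titanium enolate and tertiary C4 cation 10, the same heterolysis that underlies the known Lewis-acid cleavage of nopinones to p-menthyl cations. The vinylsilane on the same face then attacks with its silicon-bearing carbon C3, the charge passes to C2 (β to silicon), and loss of the silyl group as Me3SiCl leaves the C2=C3 alkene of enolate 11, which water protonates at C7; the closest known reaction type for this half is the vinylsilane-terminated cation–olefin cyclisation. Ring A closes in the 6-endo-trig mode, the 5-exo alternative being disfavoured because it would put the charge α to silicon. No stereocentre is formed: C5, C9 and C10 are carried through, and the cis ring fusion follows from the syn placement of tether and C4 set in step 4. The selectivity needed is capture of the cation ahead of proton loss (isopropenyl or isopropylidene ketone) and of irreversible chloride capture; it is secured by the tether held within reach on the cation face, by the (Z)-geometry that makes the C–Si bond axial and parallel to the developing p orbital in a chair-like transition state, by re-ionisation of any tertiary chloride under TiCl4, and by the hindered pyridine that removes HCl before it can protodesilylate the vinylsilane.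

Step 7
Reactants: 12 cis-fused 2-en-8-one keto ester
Product: 13 saturated keto ester [methyl (4,4,10-trimethyl-8-oxodecal-9-yl)acetate; 5β-H 10β-CH3 9β-arm]
Conditions: H2 (1 atm), Pd/C, EtOAc, rt
Reagents that add atoms: none
Why: Heterogeneous catalytic hydrogenation of the cis-disubstituted ring A alkene; ketone and ester are untouched, the neutral conditions leave C9 alone, and no stereocentre is formed.

Step 8
Reactants: 13 saturated keto ester
Product: 14 8α-hydroxy ester [methyl (8α-hydroxy-4,4,8β,10-tetramethyldecal-9β-yl)acetate]
Conditions: MeLi, CeCl3, THF, −78 °C; aq NH4Cl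
Reagents that add atoms: methylcerium dichloride, C[Ce](Cl)Cl (from methyllithium, [Li]C, and CeCl3)
Why: Organocerium 1,2-addition; in the favoured chair of ring B the ring A carbon C1 is axial on the α face and blocks it, so methyl should enter on the equatorial trajectory from the convex β face and give 8β-CH3/8α-OH, while the non-basic reagent leaves C9 unepimerised and should react with the ketone faster than with the ester at −78 °C.

Step 9
Reactants: 14 8α-hydroxy ester
Product: 15 8α,12-diol [9β-(2-hydroxyethyl)-4,4,8β,10-tetramethyldecalin-8α-ol]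
Conditions: LiAlH4, THF, 0 °C to rt; H2O, aq NaOH
Reagents that add atoms: none
Why: Hydride reduction of the ester to the primary alcohol; the tertiary alkoxide and the ring stereocentres are not affected.

Step 10
Reactants: 15 8α,12-diol
Product: 16 12-iodo-8α-ol [9β-(2-iodoethyl)-4,4,8β,10-tetramethyldecalin-8α-ol]
Conditions: I2, PPh3, imidazole, CH2Cl2, 0 °C to rt
Reagents that add atoms: iodine, II
Why: Appel-type iodination is selective for the primary alcohol; the tertiary 8α-OH is trans-diaxial to the C9 arm and cannot close a tetrahydrofuran onto C12.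

Step 11
Reactants: 16 12-iodo-8α-ol
Product: 17 12-iodo 8α-trimethylsilyl ether
Conditions: Me3SiOTf, 2,6-lutidine, CH2Cl2, −78 to 0 °C
Reagents that add atoms: trimethylsilyl trifluoromethanesulfonate, C[Si](C)(C)OS(=O)(=O)C(F)(F)F
Why: Silylation of the hindered tertiary alcohol with the silyl triflate removes the acidic OH before lithium–iodine exchange.

Step 12
Reactants: 18 1-(trimethylsilyl)propyne; 19 geranyl bromide
Product: 22 (E)-6,10-dimethylundeca-5,9-dien-1-yne, via 3-lithio-1-(trimethylsilyl)propyne 20 (not isolated), via silyl enyne 21 (not isolated)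
Conditions: n-BuLi, THF, −78 °C; then 19, −78 °C to rt; then K2CO3, MeOH, rt
Reagents that add atoms: none
Why: Propargylic lithiation of the silylpropyne and SN2 alkylation by the allylic bromide, followed by protodesilylation of the alkynylsilane with methanolic carbonate; the (E)-alkene of the geranyl unit is not involved.

Step 13
Reactants: 22 (E)-6,10-dimethylundeca-5,9-dien-1-yne
Product: 24 (1E,5E)-1-iodo-2,6,10-trimethylundeca-1,5,9-triene, via alkenylalane 23 (not isolated)
Conditions: Me3Al, Cp2ZrCl2 (0.25 equiv), CH2Cl2, 0 °C to rt; then I2, THF, −30 to 0 °C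
Reagents that add atoms: trimethylaluminium, C[Al](C)C; iodine, II
Why: Negishi zirconium-catalysed carboalumination adds CH3–Al syn across the terminal alkyne with aluminium at the terminus, and iodinolysis with retention gives the (E)-trisubstituted vinyl iodide.

Step 14
Reactants: 17 12-iodo 8α-trimethylsilyl ether; 24 (1E,5E)-1-iodo-2,6,10-trimethylundeca-1,5,9-triene
Product: 27 trimethylsilyl ether of the target, via C12 alkyllithium 25 (not isolated), via methoxyborate 26 (not isolated)
Conditions: t-BuLi (2 equiv), Et2O, −78 °C; 9-MeO-9-BBN, THF, −78 °C to rt; then 24, PdCl2(dppf) (cat.), AsPh3, aq K3PO4, DMF, rt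
Reagents that add atoms: none
Why: B-alkyl Suzuki–Miyaura coupling; lithium–iodine exchange and capture by the methoxyborane give the borate, which transfers its primary alkyl group to palladium and couples with the vinyl iodide with retention of the (E)-geometry, forming C12–C13.

Step 15
Reactants: 27 trimethylsilyl ether of the target
Product: 28 target [(5R,8R,9R,10S); cis-fused 8α-ol with the (3E,7E)-4,8,12-trimethyltrideca-3,7,11-trienyl chain on C9]
Conditions: Bu4NF, THF, 0 °C to rt
Reagents that add atoms: none
Why: Fluoride cleavage of the silyl ether frees the tertiary alcohol without touching the triene or any stereocentre.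

**Compound list**

1 | (1S,5S)-(−)-verbenone | CC1=CC(=O)[C@H]2C[C@@H]1C2(C)C | starting material
2 | 10-bromoverbenone, 4-(bromomethyl)-6,6-dimethylbicyclo[3.1.1]hept-3-en-2-one | BrCC1=CC(=O)[C@H]2C[C@@H]1C2(C)C | intermediate
3 | tributyl[(trimethylsilyl)ethynyl]stannane | CCCC[Sn](CCCC)(CCCC)C#C[Si](C)(C)C | starting material
4 | 4-[3-(trimethylsilyl)prop-2-ynyl]-6,6-dimethylbicyclo[3.1.1]hept-3-en-2-one | C[Si](C)(C)C#CCC1=CC(=O)[C@H]2C[C@@H]1C2(C)C | intermediate
5 | 4-[(Z)-3-(trimethylsilyl)prop-2-enyl]-6,6-dimethylbicyclo[3.1.1]hept-3-en-2-one | C[Si](C)(C)/C=C\CC1=CC(=O)[C@H]2C[C@@H]1C2(C)C | intermediate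
6 | 4-methyl-4-[(Z)-3-(trimethylsilyl)allyl]nopinone (methyl anti, silylallyl syn to the gem-dimethyl bridge) | C[C@@]1(C/C=C\[Si](C)(C)C)CC(=O)[C@H]2C[C@@H]1C2(C)C | intermediate
7 | methyl bromoacetate | COC(=O)CBr | starting material
8 | lithium enolate of 6 | C[C@@]1(C/C=C\[Si](C)(C)C)C=C(O[Li])[C@H]2C[C@@H]1C2(C)C | intermediate (not isolated)
9 | key precursor: 4-methyl-4-[(Z)-3-(trimethylsilyl)allyl]nopinone with CH2CO2CH3 on C3, anti to the gem-dimethyl bridge | C[C@@]1(C/C=C\[Si](C)(C)C)[C@@H](CC(=O)OC)C(=O)[C@H]2C[C@@H]1C2(C)C | intermediate
10 | ring-opened tertiary C4 cation with titanium enolate at C7=C8 | C[C@@]1(C/C=C\[Si](C)(C)C)[C@@H](CC(=O)OC)C(O[Ti-](Cl)(Cl)(Cl)Cl)=CC[C@@H]1[C+](C)C | intermediate (not isolated)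
11 | trichlorotitanium enolate of 12 | COC(=O)C[C@@H]1[C@@]2(C)CC=CC(C)(C)[C@H]2CC=C1O[Ti](Cl)(Cl)Cl | intermediate (not isolated)
12 | cis-fused 2-en-8-one keto ester (5β-H, 10β-CH3, 9β-CH2CO2CH3) | COC(=O)C[C@@H]1[C@@]2(C)CC=CC(C)(C)[C@H]2CCC1=O | intermediate
13 | saturated cis-fused 8-keto ester | COC(=O)C[C@@H]1[C@@]2(C)CCCC(C)(C)[C@H]2CCC1=O | intermediate
14 | 8α-hydroxy-8β-methyl ester | COC(=O)C[C@@H]1[C@@]2(C)CCCC(C)(C)[C@H]2CC[C@@]1(C)O | intermediate
15 | 8α,12-diol | OCC[C@@H]1[C@@]2(C)CCCC(C)(C)[C@H]2CC[C@@]1(C)O | intermediate
16 | 12-iodo-8α-ol | ICC[C@@H]1[C@@]2(C)CCCC(C)(C)[C@H]2CC[C@@]1(C)O | intermediate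
17 | 12-iodo 8α-trimethylsilyl ether | ICC[C@@H]1[C@@]2(C)CCCC(C)(C)[C@H]2CC[C@@]1(C)O[Si](C)(C)C | intermediate
18 | 1-(trimethylsilyl)propyne | CC#C[Si](C)(C)C | starting material
19 | geranyl bromide | CC(C)=CCC/C(C)=C/CBr | starting material
20 | 3-lithio-1-(trimethylsilyl)propyne | [Li]CC#C[Si](C)(C)C | intermediate (not isolated)
21 | (E)-6,10-dimethyl-1-(trimethylsilyl)undeca-5,9-dien-1-yne | CC(C)=CCC/C(C)=C/CCC#C[Si](C)(C)C | intermediate (not isolated)
22 | (E)-6,10-dimethylundeca-5,9-dien-1-yne | CC(C)=CCC/C(C)=C/CCC#C | intermediate
23 | dimethyl[(1E,5E)-2,6,10-trimethylundeca-1,5,9-trienyl]alane | CC(C)=CCC/C(C)=C/CC/C(C)=C/[Al](C)C | intermediate (not isolated)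
24 | (1E,5E)-1-iodo-2,6,10-trimethylundeca-1,5,9-triene | CC(C)=CCC/C(C)=C/CC/C(C)=C/I | intermediate
25 | C12 alkyllithium from 17 | [Li]CC[C@@H]1[C@@]2(C)CCCC(C)(C)[C@H]2CC[C@@]1(C)O[Si](C)(C)C | intermediate (not isolated)
26 | lithium B-alkyl-B-methoxy-9-borabicyclo[3.3.1]nonane borate from 25 | [Li+].CO[B-]3(CC[C@@H]1[C@@]2(C)CCCC(C)(C)[C@H]2CC[C@@]1(C)O[Si](C)(C)C)C4CCCC3CCC4 | intermediate (not isolated)
27 | trimethylsilyl ether of the target | CC(C)=CCC/C(C)=C/CC/C(C)=C/CC[C@@H]1[C@@]2(C)CCCC(C)(C)[C@H]2CC[C@@]1(C)O[Si](C)(C)C | intermediate
28 | CNP0389811.1, (5R,8R,9R,10S) cis-fused 8α-ol | CC(C)=CCC/C(C)=C/CC/C(C)=C/CC[C@@H]1[C@@]2(C)CCCC(C)(C)[C@H]2CC[C@@]1(C)O | target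

**Step count**

Total step count: 15. Longest linear sequence: 13 (steps 1–11, 14, 15); steps 12–13 make the side-chain iodide.

**Steps most likely to fail**

1. Step 6 (the step labelled as a proposed new method). What may go wrong: ring opening without ring closure, because proton loss from the cation or chloride capture outruns attack by the vinylsilane, or protodesilylation of the tether before ionisation. Fallback with known chemistry, setting out from 9 and returning at 12: the two events are separated. Iodotrimethylsilane (Me3SiCl, NaI, MeCN, 0 °C) carries out the established iodosilane cleavage of the nopinone cyclobutane and, after aqueous work-up, gives the ring-opened tertiary iodide F1. Silver trifluoromethanesulfonate with 2,6-di-tert-butyl-4-methylpyridine in CH2Cl2 at −78 °C then abstracts iodide, and the free tertiary cation, no longer paired with a titanium chloride that can return chloride or HCl, undergoes the known vinylsilane-terminated cation–olefin cyclisation to 12.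

2. Step 8. What may go wrong: insufficient or reversed facial selectivity at C8 (methyl entering from the α face gives the 8-epimer, whose alkoxide would lactonise onto the cis arm), or competing addition to the ester. Fallback, setting out from 13 and returning at 15: carbon and oxygen exchange roles. Non-basic, ketone-selective methylenation (Zn, CH2Br2, TiCl4, THF) gives the 8(17)-methylene ester F2 without epimerising C9. mCPBA follows the same steric bias as the methyl reagent and, if that bias is toward the α face, gives the 8α,17-spiro-epoxide F3. LiAlH4 opens the epoxide at its CH2 terminus and reduces the ester, giving diol 15.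

3. Step 3. What may go wrong: over-reduction of the vinylsilane, palladium-mediated migration of the skipped diene into conjugation with the enone, or partial loss of the (Z)-geometry. Fallback, setting out from 2 and returning at 5 (bypassing 4): the geometry is brought in ready-made. Pd(PPh3)4-catalysed cis-addition of Me3Si–SnBu3 to acetylene gives (Z)-tributyl[2-(trimethylsilyl)ethenyl]stannane F4, and Stille coupling of this stannane with bromide 2 (Pd2(dba)3, P(2-furyl)3, THF) gives 5 with retention of alkene geometry.

Further compounds
F1 | step 6 | methyl {3-(2-iodopropan-2-yl)-2-methyl-6-oxo-2-[(Z)-3-(trimethylsilyl)prop-2-enyl]cyclohexyl}acetate (ring-opened tertiary iodide) | C[C@@]1(C/C=C\[Si](C)(C)C)[C@@H](CC(=O)OC)C(=O)CC[C@@H]1C(C)(C)I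
F2 | step 8 | 8(17)-methylene ester, methyl (4,4,10-trimethyl-8-methylenedecal-9β-yl)acetate | COC(=O)C[C@@H]1[C@@]2(C)CCCC(C)(C)[C@H]2CCC1=C
F3 | step 8 | 8α,17-spiro-epoxide ester | COC(=O)C[C@@H]1[C@@]2(C)CCCC(C)(C)[C@H]2CC[C@]13CO3
F4 | step 3 | (Z)-tributyl[2-(trimethylsilyl)ethenyl]stannane | CCCC[Sn](CCCC)(CCCC)/C=C\[Si](C)(C)C
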